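1. One micromolar of added ligand takes one micromolar of catalyst into idle complex, an off-cycle form. Catalyst charged minus added ligand charged, here −4.00 µM, is the catalyst margin. It is the floor under free catalyst when positive, and in the reactions considered the rate of making left-handed product is proportional to free catalyst at given substrate and partner.

all flasks: left-handed substrate 20 mM; right-handed substrate 20 mM; added ligand 24 µM
- teal: coupling partner 20 mM; catalyst 28 µM; run made earlier
- ochre: coupling partner 20 mM; catalyst 44 µM; run made earlier
- flask: coupling partner 20.0 mM; catalyst 20 µM

| teal: time / h | teal: left-handed product / % | ochre: time / h | ochre: left-handed product / % |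
|---|---|---|---|
| 1.50 | 3.8 | 4.00 | 11.9 |
| 5.00 | 8.1 | 8.00 | 17.3 |
| 8.00 | 10.7 | 12.0 | 21.1 |
| 12.0 | 12.7 | 15.0 | 23.7 |
| 20.0 | 15.6 | 20.0 | 27.1 |
| 25.0 | 17.4 | 25.0 | 28.3 |

(standard deviation of a reading: 0.5 percentage points)

- apparent order in coupling partner when 10% of the left-handed substrate and right-handed substrate together are converted (percent change of the rate of making left-handed product for one percent more coupling partner charged)
- factor on the rate of making left-handed product when 10% of the left-handed substrate and right-handed substrate together are converted if catalyst is charged twice over

2. The margin is 4.00 µM in teal and 20.0 µM in ochre. The teal rate of making left-handed product, read from the readings, fell about 6.99-fold between the first 1.50 h and the stretch from 12.0 h to 20.0 h, a fall spread over hours.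

3. Turning up the catalyst: charged twice over, the flask's margin becomes 16.0 µM. The flask itself has surplus ligand and no floor, so this reckoning estimates its free catalyst at 10% conversion, called the mark here, below teal's floor of 4.00 µM. That estimates a factor above 4.00.

4. Turning up the coupling partner: at the mark, 4.00 mM of it is used, which at fixed free catalyst gives an order of 1.25. By this reckoning, more partner also brings the mark sooner, with more catalyst still free. If free catalyst falls as one over time, that adds about 1, so this reckoning gives 2.25.

5. The forecast gives 1.15 for the order and 3.8 for the factor, taking “free catalyst is about 4–6 µM”. Its factor stands below this reckoning's estimate, and its order below this reckoning's value.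

6. The simulation gives an order of 3.1 and a factor of 11.9.

    catalyst + added ligand ⇌ idle complex (K = 2.60 × 10⁶ M⁻¹, k = 482 M⁻¹ min⁻¹)
    coupling partner + catalyst + left-handed substrate → catalyst + left-handed product (k = 2590 M⁻² min⁻¹)
    coupling partner + catalyst + right-handed substrate → catalyst + right-handed product (k = 718 M⁻² min⁻¹)

7. In the flask, the step to left-handed product did half of its turnover up to 20.0 h by 3.02 h, while free catalyst fell to 39.6% of its charge at 2.00 h and 10.4% at 10.0 h. The flask reached the mark at 13.1 h with 91.4% of the catalyst as idle complex, leaving 1.72 µM free, and the margin of the doubled charge, 16.0 µM, is 9.30 times that, under the factor of 11.9. At 20.0 h the flask held 8.81% left-handed product and 92.9% of its catalyst as idle complex.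

The data are simulated with constants of no real substance; noise was put on by code.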